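**Retrosynthetic overview** (daucane numbering: C1 = quaternary ring-fusion carbon with CH3, C4 = carbinol carbon with OH and isopropyl, C5 = ring-fusion CH, C6 = ester-bearing carbon, C8=C9–C10(=O) = enone)
1. The vanillate ester is put on the C6 hydroxyl of the bicyclic diol enone last, with the phenol masked as its acetate.
2. The seven-membered ring is formed last: ring-closing metathesis makes C8=C9 from a vinyl carbinol on C1 and a methallyl carbinol on C5, then allylic oxidation at C10.
3. The cyclopentane is formed before it by an intramolecular aldol addition of C5 (α-carbon of the C6 aldehyde) to the ketone carbon C4. This works because C4(OH)–C5(H)–C6(O) is a β-hydroxy carbonyl triad inside the five-membered ring, and C4 and C6 are 1,5-related across quaternary C1.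
4. That 1,5-keto-aldehyde is released by ozonolysis of a temporary cyclohexene ring (formed first), the Diels–Alder adduct of methacrolein and 2-isopropylbutadiene; the catalytic asymmetric cycloaddition sets C1.
5. Stereochemical relay: C1 (catalyst) → C5 and C4 (aldol) → C6 (chelation-controlled allylation); C10 is carried as an uncontrolled carbinol and later oxidised.

Key step: step 5

Assumption: the (S)-diphenylprolinol-derived o-tolyl oxazaborolidine is taken as the catalyst enantiomer whose triflimide salt gives the (S)-configured Diels–Alder adduct; if the sense is opposite, its mirror image is used.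
Assumption: the enamine of the keto-aldehyde follows the usual acid-directed face preference of proline enamines, which makes D-proline the matched catalyst for the configuration needed at C5; if the sense is opposite, L-proline is used.

Step 1
Reactants: 1 2-chlorobuta-1,3-diene (chloroprene)
Product: 2 2-(propan-2-yl)buta-1,3-diene
Conditions: i-PrMgCl, NiCl2(dppp) (1 mol%), Et2O, 0 °C to rt
Reagents that add atoms: isopropylmagnesium chloride, CC(C)[Mg]Cl
Why: Kumada coupling of the vinylic chloride with the secondary Grignard reagent should give the 2-alkyl diene, the bidentate phosphine keeping the isopropyl group from isomerising; no stereocenter is formed.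

Step 2
Reactants: 2 2-(propan-2-yl)buta-1,3-diene; 3 2-methylprop-2-enal (methacrolein)
Product: 4 (1S)-1-methyl-4-(propan-2-yl)cyclohex-3-ene-1-carbaldehyde
Conditions: (S)-o-tolyl oxazaborolidine from α,α-diphenylprolinol (10 mol%), Tf2NH (10 mol%), CH2Cl2, −78 °C
Reagents that add atoms: none
Why: Catalytic enantioselective Diels–Alder reaction in which the cationic oxazaborolidine binds s-trans methacrolein and blocks one face, so that the 2-substituted diene adds with 1,4 ("para") regiochemistry and the catalyst alone sets the quaternary C1.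

Step 3
Reactants: 4 (1S)-1-methyl-4-(propan-2-yl)cyclohex-3-ene-1-carbaldehyde
Product: 6 triethyl({1-[(1S)-1-methyl-4-(propan-2-yl)cyclohex-3-en-1-yl]prop-2-en-1-yl}oxy)silane (both epimers at the silyloxy carbon), via allylic alcohol 5 (not isolated)
Conditions: CH2=CHMgBr, THF, −78 to 0 °C; then TESCl, imidazole (cat.), DMF, rt
Reagents that add atoms: vinylmagnesium bromide, C=C[Mg]Br; chlorotriethylsilane, CC[Si](Cl)(CC)CC
Why: Grignard 1,2-addition to the non-enolisable aldehyde followed by O-silylation; the new carbinol center C10 is left uncontrolled because it becomes the ketone in step 8, and the silyl ether both prevents lactol formation with the later aldehyde and makes this substituent of C1 clearly larger than methyl.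

Step 4
Reactants: 6 triethyl({1-[(1S)-1-methyl-4-(propan-2-yl)cyclohex-3-en-1-yl]prop-2-en-1-yl}oxy)silane
Product: 8 (3S)-3,7-dimethyl-6-oxo-3-{1-[(triethylsilyl)oxy]prop-2-en-1-yl}octanal, via secondary ozonide 7 (not isolated)
Conditions: O3, CH2Cl2, −78 °C (Sudan Red 7B end point); then Me2S, −78 °C to rt
Reagents that add atoms: ozone, [O-][O+]=O
Why: Ozonolysis with reductive work-up should cleave the electron-rich trisubstituted ring alkene far faster than the monosubstituted vinyl group, which is deactivated by the allylic oxygen and shielded by the quaternary center, opening the temporary ring to the 1,5-keto-aldehyde without touching C1.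

Step 5
Reactants: 8 (3S)-3,7-dimethyl-6-oxo-3-{1-[(triethylsilyl)oxy]prop-2-en-1-yl}octanal
Product: 9 (1R,2R,5S)-2-hydroxy-5-methyl-2-(propan-2-yl)-5-{1-[(triethylsilyl)oxy]prop-2-en-1-yl}cyclopentane-1-carbaldehyde
Conditions: D-proline (30 mol%), DMSO, rt
Reagents that add atoms: none
Why: The secondary amine condenses only with the aldehyde, and the enamine carbon C5 adds to the isopropyl ketone carbon C4 through a transition state in which the carboxylic acid of the catalyst bridges to the ketone oxygen; hydrolysis releases the β-hydroxy aldehyde and the catalyst. The closest known reaction type is the proline-catalysed intramolecular enolexo aldol addition (Hajos–Parrish-type enamine catalysis), as used in the ozonolysis/aldol ring contraction of cyclohexenes to cyclopentanecarbaldehydes. The cyclopentane closes in the 5-(enolexo)-exo-trig mode, favoured by the gem-disubstitution at C1 (Thorpe–Ingold effect). C4 is set by the acid-bridged, then hydrogen-bonded arrangement that places the new hydroxyl cis and the isopropyl group trans to the formyl group; C5 is set by the quaternary C1, the formyl group taking the face of the small methyl group and staying trans to the bulky silyloxyallyl group (all three large groups pseudo-equatorial), a modest substrate preference that the face selectivity of the D-proline enamine should reinforce and that retro-aldol equilibration also serves. The step needs the aldehyde as donor, the ketone as acceptor and no dehydration: the hindered α-branched ketone does not form an enamine, C1 carries no hydrogen, the silyl ether excludes lactol formation, and the zwitterionic catalyst at room temperature is too mild to eliminate the tertiary hydroxyl.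

Step 6
Reactants: 9 (1R,2R,5S)-2-hydroxy-5-methyl-2-(propan-2-yl)-5-{1-[(triethylsilyl)oxy]prop-2-en-1-yl}cyclopentane-1-carbaldehyde
Product: 11 (1R,2S,3S)-2-[(1S)-1-hydroxy-3-methylbut-3-en-1-yl]-3-(1-hydroxyprop-2-en-1-yl)-3-methyl-1-(propan-2-yl)cyclopentan-1-ol, via triethylsilyl ether 10 (not isolated)
Conditions: indium powder, 3-bromo-2-methylprop-1-ene, THF–H2O (1:1), rt; then 1 M HCl, rt
Reagents that add atoms: 3-bromo-2-methylprop-1-ene, C=C(C)CBr
Why: Barbier-type indium allylation in aqueous medium, in which trivalent indium chelates the C4 hydroxyl and the formyl oxygen so that the allyl group adds to the exposed face of the chelate and sets C6 as S, after which dilute acid removes the silyl ether.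

Step 7
Reactants: 11 (1R,2S,3S)-2-[(1S)-1-hydroxy-3-methylbut-3-en-1-yl]-3-(1-hydroxyprop-2-en-1-yl)-3-methyl-1-(propan-2-yl)cyclopentan-1-ol
Product: 12 (3R,3aS,4S,8aS)-6,8a-dimethyl-3-(propan-2-yl)-1,2,3,3a,4,5,8,8a-octahydroazulene-3,4,8-triol (both C8 epimers)
Conditions: second-generation Grubbs catalyst (5 mol%), CH2Cl2 (5 mM), 40 °C
Reagents that add atoms: none
Why: Ring-closing metathesis of the vinyl carbinol with the 1,1-disubstituted alkene should close the seven-membered ring (trans-fused, because the two arms are trans on the cyclopentane) with loss of ethene and without change at any stereocenter.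

Step 8
Reactants: 12 (3R,3aS,4S,8aS)-6,8a-dimethyl-3-(propan-2-yl)-1,2,3,3a,4,5,8,8a-octahydroazulene-3,4,8-triol
Product: 13 (3R,3aS,4S,8aS)-3,4-dihydroxy-6,8a-dimethyl-3-(propan-2-yl)-2,3,3a,4,5,8a-hexahydroazulen-8(1H)-one
Conditions: MnO2 (20 equiv), CH2Cl2, rt
Reagents that add atoms: none
Why: Allylic oxidation with activated MnO2 should convert both C10 epimers of the allylic alcohol into the enone and leave the homoallylic secondary and the tertiary hydroxyl untouched.

Step 9
Reactants: 13 (3R,3aS,4S,8aS)-3,4-dihydroxy-6,8a-dimethyl-3-(propan-2-yl)-2,3,3a,4,5,8a-hexahydroazulen-8(1H)-one; 14 4-(acetyloxy)-3-methoxybenzoic acid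
Product: 15 (3R,3aS,4S,8aS)-3-hydroxy-6,8a-dimethyl-8-oxo-3-(propan-2-yl)-1,2,3,3a,4,5,8,8a-octahydroazulen-4-yl 4-(acetyloxy)-3-methoxybenzoate
Conditions: DCC, DMAP (10 mol%), CH2Cl2, 0 °C to rt
Reagents that add atoms: none
Why: Steglich esterification, selective for the secondary C6 hydroxyl because the tertiary C4 hydroxyl is too hindered to be acylated, and proceeding with retention at C6.

Step 10
Reactants: 15 (3R,3aS,4S,8aS)-3-hydroxy-6,8a-dimethyl-8-oxo-3-(propan-2-yl)-1,2,3,3a,4,5,8,8a-octahydroazulen-4-yl 4-(acetyloxy)-3-methoxybenzoate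
Product: 16 (3R,3aS,4S,8aS)-3-hydroxy-6,8a-dimethyl-8-oxo-3-(propan-2-yl)-1,2,3,3a,4,5,8,8a-octahydroazulen-4-yl 4-hydroxy-3-methoxybenzoate
Conditions: NH4OAc, MeOH–H2O (4:1), rt
Reagents that add atoms: none
Why: Near-neutral solvolysis of the phenolic acetate, which is far more labile than the hindered alkyl aryl ester, and which avoids base-induced elimination of the C6 acyloxy group through the dienolate of the enone.

**Compound list**
1 | 2-chlorobuta-1,3-diene (chloroprene) | C=CC(Cl)=C | starting material
2 | 2-(propan-2-yl)buta-1,3-diene | C=CC(=C)C(C)C | intermediate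
3 | 2-methylprop-2-enal (methacrolein) | CC(=C)C=O | starting material
4 | (1S)-1-methyl-4-(propan-2-yl)cyclohex-3-ene-1-carbaldehyde | O=C[C@]1(C)CC=C(C(C)C)CC1 | intermediate
5 | 1-[(1S)-1-methyl-4-(propan-2-yl)cyclohex-3-en-1-yl]prop-2-en-1-ol (both carbinol epimers) | C=CC(O)[C@]1(C)CC=C(C(C)C)CC1 | intermediate
6 | triethyl({1-[(1S)-1-methyl-4-(propan-2-yl)cyclohex-3-en-1-yl]prop-2-en-1-yl}oxy)silane (both epimers at the silyloxy carbon) | C=CC(O[Si](CC)(CC)CC)[C@]1(C)CC=C(C(C)C)CC1 | intermediate
7 | secondary ozonide of 6 (1,2,4-trioxolane bridging the two former ring-alkene carbons) | C=CC(O[Si](CC)(CC)CC)[C@]1(C)CC2OC(C(C)C)(CC1)OO2 | intermediate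
8 | (3S)-3,7-dimethyl-6-oxo-3-{1-[(triethylsilyl)oxy]prop-2-en-1-yl}octanal | O=CC[C@@](C)(C(O[Si](CC)(CC)CC)C=C)CCC(=O)C(C)C | intermediate
9 | (1R,2R,5S)-2-hydroxy-5-methyl-2-(propan-2-yl)-5-{1-[(triethylsilyl)oxy]prop-2-en-1-yl}cyclopentane-1-carbaldehyde | O=C[C@@H]1[C@@](C)(C(O[Si](CC)(CC)CC)C=C)CC[C@@]1(O)C(C)C | intermediate
10 | (1R,2S,3S)-2-[(1S)-1-hydroxy-3-methylbut-3-en-1-yl]-3-methyl-1-(propan-2-yl)-3-{1-[(triethylsilyl)oxy]prop-2-en-1-yl}cyclopentan-1-ol | C=C(C)C[C@H](O)[C@@H]1[C@@](C)(C(O[Si](CC)(CC)CC)C=C)CC[C@@]1(O)C(C)C | intermediate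
11 | (1R,2S,3S)-2-[(1S)-1-hydroxy-3-methylbut-3-en-1-yl]-3-(1-hydroxyprop-2-en-1-yl)-3-methyl-1-(propan-2-yl)cyclopentan-1-ol | C=C(C)C[C@H](O)[C@@H]1[C@@](C)(C(O)C=C)CC[C@@]1(O)C(C)C | intermediate
12 | (3R,3aS,4S,8aS)-6,8a-dimethyl-3-(propan-2-yl)-1,2,3,3a,4,5,8,8a-octahydroazulene-3,4,8-triol (both C8 epimers) | O[C@H]1CC(C)=CC(O)[C@@]2(C)CC[C@@](O)(C(C)C)[C@H]12 | intermediate
13 | (3R,3aS,4S,8aS)-3,4-dihydroxy-6,8a-dimethyl-3-(propan-2-yl)-2,3,3a,4,5,8a-hexahydroazulen-8(1H)-one | O[C@H]1CC(C)=CC(=O)[C@@]2(C)CC[C@@](O)(C(C)C)[C@H]12 | intermediate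
14 | 4-(acetyloxy)-3-methoxybenzoic acid | COc1cc(C(=O)O)ccc1OC(C)=O | starting material
15 | (3R,3aS,4S,8aS)-3-hydroxy-6,8a-dimethyl-8-oxo-3-(propan-2-yl)-1,2,3,3a,4,5,8,8a-octahydroazulen-4-yl 4-(acetyloxy)-3-methoxybenzoate | COc1cc(C(=O)O[C@H]2CC(C)=CC(=O)[C@@]3(C)CC[C@@](O)(C(C)C)[C@H]23)ccc1OC(C)=O | intermediate
16 | (3R,3aS,4S,8aS)-3-hydroxy-6,8a-dimethyl-8-oxo-3-(propan-2-yl)-1,2,3,3a,4,5,8,8a-octahydroazulen-4-yl 4-hydroxy-3-methoxybenzoate | COc1cc(C(=O)O[C@H]2CC(C)=CC(=O)[C@@]3(C)CC[C@@](O)(C(C)C)[C@H]23)ccc1O | target

**Step count and risks**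
Total step count: 10. Longest linear sequence: 10 steps (1 to 16); the aryl acid 14 enters at step 9.

Steps most likely to fail:

Step 5. The process at risk is insufficient facial discrimination at C5, since the substrate bias (methyl against the silyloxyallyl group) is modest, together with dehydration or retro-aldol reversal of the adduct under amine catalysis. Fallback: the ring is closed through a metal enolate instead. Starting from 8, the aldehyde is α-brominated (NBS, catalytic pyrrolidine, CH2Cl2, 0 °C) to (3R)-2-bromo-3,7-dimethyl-6-oxo-3-{1-[(triethylsilyl)oxy]prop-2-en-1-yl}octanal F2. SmI2 (2.2 equiv, THF, −78 °C) then generates the samarium enolate regiospecifically at C5, which adds to the ketone in a chelated intramolecular Reformatsky-type aldol addition and returns to 9.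

Step 4. The process at risk is over-oxidation through attack of ozone on the vinyl group. Fallback: starting from 6, mCPBA (NaHCO3, CH2Cl2, 0 °C) epoxidises only the trisubstituted ring alkene to triethyl({1-[(4S)-4-methyl-1-(propan-2-yl)-7-oxabicyclo[4.1.0]heptan-4-yl]prop-2-en-1-yl}oxy)silane F1, and H5IO6 (THF–H2O, 0 °C) cleaves the epoxide to the keto-aldehyde, returning to 8.

Step 6. The process at risk is erosion of facial selectivity at C6 through competing non-chelated addition to the hindered aldehyde. Fallback: reagent control instead of chelate control. Starting from 9, methallylboration with B-(2-methylprop-2-en-1-yl)diisopinocampheylborane (Et2O, −78 °C; NaBO3 work-up), with the reagent enantiomer chosen for the required face, sets C6 independently of the chelate and returns to 10; no new compound is made.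

Further compounds
F1 | step 4 | triethyl({1-[(4S)-4-methyl-1-(propan-2-yl)-7-oxabicyclo[4.1.0]heptan-4-yl]prop-2-en-1-yl}oxy)silane | C=CC(O[Si](CC)(CC)CC)[C@]1(C)CC2OC2(C(C)C)CC1
F2 | step 5 | (3R)-2-bromo-3,7-dimethyl-6-oxo-3-{1-[(triethylsilyl)oxy]prop-2-en-1-yl}octanal | O=CC(Br)[C@@](C)(C(O[Si](CC)(CC)CC)C=C)CCC(=O)C(C)C
F0 | step 6 | none | none
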